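The trimer is disconnected at the C4(middle)–C8(terminal) interflavan bond, the way proanthocyanidins are presumably assembled in plants. C4 of the galloylated middle C-ring is benzylic to an A-ring carrying O1, O5 and O7, so a thio leaving group there ionises to a quinone-methide-like cation. In the key step a silver salt unmasks this cation in a bromine-capped, benzyl-protected dimeric 4-thioether; the C3 gallate carbonyl bridges its α-face, and C8 of benzylated epigallocatechin attacks the β-face, forming the bond and the 3,4-trans C4 stereocentre at once. All C2/C3 centres are bought with (−)-epigallocatechin; both C4 centres are relayed from them.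

Key step: step 7

Remark: (−)-epigallocatechin, the green-tea flavan-3-ol, is taken as a commercial chiral-pool starting material. "4β" means 2,3-cis-3,4-trans, i.e. the C4 substituent lies on the ring face opposite to the 3-oxygen and the B-ring.

Step 1
Reactants: 1 (−)-epigallocatechin; 2 benzyl bromide
Product: 3 5,7,3′,4′,5′-penta-O-benzyl-(−)-epigallocatechin
Conditions: BnBr (5.3 equiv), K2CO3, degassed DMF, Ar, 0 °C → rt
Reagents that add atoms: benzyl bromide, BrCc1ccccc1
Why: Williamson ether synthesis: carbonate deprotonates only the five phenols and not the secondary C3 alcohol, so benzyl bromide O-alkylates the phenoxides, while oxygen-free, cold conditions keep the pyrogallol ring from oxidising and C2 from epimerising; no stereocentre is touched.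

Step 2
Reactants: 3 penta-O-benzyl-epigallocatechin; 4 2-ethoxyethanol
Product: 5 penta-O-benzyl-4β-(2-ethoxyethoxy)-epigallocatechin
Conditions: DDQ (2 equiv), 2-ethoxyethanol (5 equiv), CH2Cl2, rt
Reagents that add atoms: 2-ethoxyethanol, CCOCCO
Why: Benzylic C–H oxidation by DDQ: hydride abstraction at C4, activated by O1 and the 5,7-dialkoxy A-ring, gives a quinone-methide cation that the alcohol captures on the β-face, anti to the α-oriented 3-OH and B-ring, which sets C4 as 3,4-trans.

Step 3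
Reactants: 5 penta-O-benzyl-4β-(2-ethoxyethoxy)-epigallocatechin; 6 N-bromosuccinimide
Product: 7 8-bromo-penta-O-benzyl-4β-(2-ethoxyethoxy)-epigallocatechin
Conditions: NBS (1.0 equiv), CH2Cl2, −40 → 0 °C
Reagents that add atoms: N-bromosuccinimide, O=C1CCC(=O)N1Br
Why: Electrophilic aromatic bromination: C8 of the phloroglucinol-type A-ring (ortho to O1 and O7, para to O5) is its most reactive and less hindered position, and acid-free NBS leaves the C4 ether and the stereocentres untouched.

Step 4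
Reactants: 5 penta-O-benzyl-4β-(2-ethoxyethoxy)-epigallocatechin; 8 2,6-dimethylbenzenethiol
Product: 9 penta-O-benzyl-4β-(2,6-dimethylphenylthio)-epigallocatechin
Conditions: thiol (5 equiv), BF3·OEt2 (0.3 equiv), CH2Cl2, −78 → −30 °C
Reagents that add atoms: 2,6-dimethylbenzenethiol, Cc1cccc(C)c1S
Why: Lewis-acid SN1 substitution of the thiolysis type: BF3 ionises the C4–O bond and the thiol, used in excess so that it outruns C8 of a second molecule, adds to the cation on the β-face anti to the 3-OH and B-ring, giving the 3,4-trans sulfide.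

Step 5
Reactants: 9 penta-O-benzyl-4β-(2,6-dimethylphenylthio)-epigallocatechin; 10 3,4,5-tris(benzyloxy)benzoic acid
Product: 11 penta-O-benzyl-4β-(2,6-dimethylphenylthio)-epigallocatechin 3-O-[3,4,5-tris(benzyloxy)benzoate]
Conditions: DCC (1.5 equiv), DMAP (cat.), CH2Cl2, rt
Reagents that add atoms: 3,4,5-tris(benzyloxy)benzoic acid, O=C(O)c1cc(OCc2ccccc2)c(OCc2ccccc2)c(OCc2ccccc2)c1
Why: Steglich esterification: the acyl-pyridinium formed from 10, DCC and DMAP acylates the hindered axial C3 hydroxyl with retention, the sulfide and benzyl ethers being inert.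

Step 6
Reactants: 7 8-bromo-penta-O-benzyl-4β-(2-ethoxyethoxy)-epigallocatechin; 11 thioether gallate (1.5 equiv)
Product: 12 [8-bromo-penta-O-benzyl-epigallocatechin]-(4β→8)-[penta-O-benzyl-4β-(2,6-dimethylphenylthio)-epigallocatechin 3-O-tri-O-benzylgallate]
Conditions: TMSOTf (0.2 equiv), 4 Å MS, CH2Cl2, −78 °C; then Et3N
Reagents that add atoms: none
Why: Friedel–Crafts alkylation under hard Lewis-acid activation: the oxophilic silyl triflate ionises the C4–O bond of 7 but not the hindered, weakly basic aryl sulfide of 11 at −78 °C, C8 of 11 attacks the cation on the β-face anti to the α 3-OH and B-ring (setting the upper C4 as 3,4-trans), and the C8 bromine of 7 excludes self-condensation.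

Step 7
Reactants: 12 bromo-capped dimeric 4β-thioether gallate; 3 penta-O-benzyl-epigallocatechin (3 equiv)
Product: 14 benzyl-protected bromo-capped trimer, via C3/C4-bridged acyloxonium ion 13 (not isolated)
Conditions: AgOTf (1.5 equiv), 4 Å MS, CH2Cl2, dark, −78 → −30 °C; then Et3N
Reagents that add atoms: none
Why: Ag(I), a soft thiophile, binds the aryl sulfide and the C4–S bond ionises (SN1) to the C4 cation of the middle C-ring, which is stabilised as an ortho/para-quinone-methide oxocarbenium by O1, O5 and O7 of its A-ring, the same electrophile as the extension unit of proanthocyanidin biosynthesis; C8 of 3 then attacks and rearomatises (Friedel–Crafts alkylation). The closest known reaction types are the thiophile-promoted coupling of flavan-4-yl thioethers with flavan-3-ols and the hard/soft orthogonal activation used in oligocatechin assembly. No ring of the target is closed; the only ring formed is the transient five-membered dioxolenium ring of 13, closed by attack of the gallate carbonyl oxygen on C4 (anchimeric assistance) and reopened by the nucleophile. The new C4 stereocentre is controlled by the C3 ester and the C2 aryl group: both lie on the α-face, the acyloxonium bridge blocks that face, and the arene enters on the β-face with inversion at C4, giving the 2,3-cis-3,4-trans (4β) bond. The step needs C8-over-C6 regioselectivity in 3, secured because C8 (between O1 and one benzyloxy group) is less hindered than C6 (between two benzyloxy groups), and it needs the dimer not to react with itself, secured by the bromine on C8 of the upper unit and the substituted C8 of the middle unit. The triflic acid set free keeps any O-alkylation at the free 3-hydroxyls reversible, so material should funnel to the C–C product.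

Step 8
Reactants: 14 benzyl-protected bromo-capped trimer
Product: 15 epigallocatechin-(4β→8)-epigallocatechin 3-O-gallate-(4β→8)-epigallocatechin
Conditions: H2 (1 atm), 20% Pd(OH)2/C, NaOAc (1.2 equiv), THF–MeOH–H2O, rt; filtration under Ar, lyophilisation
Reagents that add atoms: none
Why: Catalytic hydrogenolysis: Pd(OH)2/C cleaves the eighteen benzyl ethers and the aryl C–Br bond in one operation while sodium acetate buffers the HBr, so the acid-labile interflavan bonds, the gallate ester and all stereocentres remain.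

Compound list

1 | (−)-epigallocatechin, (2R,3R)-2-(3,4,5-trihydroxyphenyl)chromane-3,5,7-triol | O[C@@H]1Cc2c(O)cc(O)cc2O[C@@H]1c1cc(O)c(O)c(O)c1 | starting material
2 | benzyl bromide | BrCc1ccccc1 | starting material
3 | 5,7,3′,4′,5′-penta-O-benzyl-(−)-epigallocatechin (2R,3R; free 3-OH) | O[C@@H]1Cc2c(OCc5ccccc5)cc(OCc5ccccc5)cc2O[C@@H]1c1cc(OCc5ccccc5)c(OCc5ccccc5)c(OCc5ccccc5)c1 | intermediate
4 | 2-ethoxyethanol | CCOCCO | starting material
5 | 5,7,3′,4′,5′-penta-O-benzyl-4β-(2-ethoxyethoxy)-epigallocatechin (2,3-cis-3,4-trans) | O[C@@H]1[C@@H](OCCOCC)c2c(OCc5ccccc5)cc(OCc5ccccc5)cc2O[C@@H]1c1cc(OCc5ccccc5)c(OCc5ccccc5)c(OCc5ccccc5)c1 | intermediate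
6 | N-bromosuccinimide | O=C1CCC(=O)N1Br | starting material
7 | 8-bromo-5,7,3′,4′,5′-penta-O-benzyl-4β-(2-ethoxyethoxy)-epigallocatechin | O[C@@H]1[C@@H](OCCOCC)c2c(OCc5ccccc5)cc(OCc5ccccc5)c(Br)c2O[C@@H]1c1cc(OCc5ccccc5)c(OCc5ccccc5)c(OCc5ccccc5)c1 | intermediate
8 | 2,6-dimethylbenzenethiol | Cc1cccc(C)c1S | starting material
9 | 5,7,3′,4′,5′-penta-O-benzyl-4β-(2,6-dimethylphenylthio)-epigallocatechin (2,3-cis-3,4-trans) | O[C@@H]1[C@@H](Sc2c(C)cccc2C)c2c(OCc5ccccc5)cc(OCc5ccccc5)cc2O[C@@H]1c1cc(OCc5ccccc5)c(OCc5ccccc5)c(OCc5ccccc5)c1 | intermediate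
10 | 3,4,5-tris(benzyloxy)benzoic acid | O=C(O)c1cc(OCc2ccccc2)c(OCc2ccccc2)c(OCc2ccccc2)c1 | starting material
11 | 5,7,3′,4′,5′-penta-O-benzyl-4β-(2,6-dimethylphenylthio)-epigallocatechin 3-O-[3,4,5-tris(benzyloxy)benzoate] | O=C(O[C@@H]1[C@@H](Sc2c(C)cccc2C)c2c(OCc5ccccc5)cc(OCc5ccccc5)cc2O[C@@H]1c1cc(OCc5ccccc5)c(OCc5ccccc5)c(OCc5ccccc5)c1)c1cc(OCc5ccccc5)c(OCc5ccccc5)c(OCc5ccccc5)c1 | intermediate
12 | [8-bromo-penta-O-benzyl-epigallocatechin]-(4β→8)-[penta-O-benzyl-4β-(2,6-dimethylphenylthio)-epigallocatechin 3-O-tri-O-benzylgallate] | O=C(O[C@@H]1[C@@H](Sc2c(C)cccc2C)c2c(OCc5ccccc5)cc(OCc5ccccc5)c([C@H]3c4c(OCc5ccccc5)cc(OCc5ccccc5)c(Br)c4O[C@H](c4cc(OCc5ccccc5)c(OCc5ccccc5)c(OCc5ccccc5)c4)[C@@H]3O)c2O[C@@H]1c1cc(OCc5ccccc5)c(OCc5ccccc5)c(OCc5ccccc5)c1)c1cc(OCc5ccccc5)c(OCc5ccccc5)c(OCc5ccccc5)c1 | intermediate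
13 | C3/C4-bridged acyloxonium (2-aryl-1,3-dioxolan-2-ylium) ion of the dimer, both ring oxygens on the α-face of the middle C-ring (not isolated) | [C+]1(c6cc(OCc5ccccc5)c(OCc5ccccc5)c(OCc5ccccc5)c6)O[C@@H]2[C@H](O1)c3c(OCc5ccccc5)cc(OCc5ccccc5)c([C@H]4c7c(OCc5ccccc5)cc(OCc5ccccc5)c(Br)c7O[C@H](c7cc(OCc5ccccc5)c(OCc5ccccc5)c(OCc5ccccc5)c7)[C@@H]4O)c3O[C@@H]2c6cc(OCc5ccccc5)c(OCc5ccccc5)c(OCc5ccccc5)c6 | intermediate
14 | [8-bromo-penta-O-benzyl-epigallocatechin]-(4β→8)-[penta-O-benzyl-epigallocatechin 3-O-tri-O-benzylgallate]-(4β→8)-[penta-O-benzyl-epigallocatechin] | O=C(O[C@@H]1[C@@H](c2c(OCc5ccccc5)cc(OCc5ccccc5)c3c2O[C@H](c2cc(OCc5ccccc5)c(OCc5ccccc5)c(OCc5ccccc5)c2)[C@H](O)C3)c2c(OCc5ccccc5)cc(OCc5ccccc5)c([C@H]3c4c(OCc5ccccc5)cc(OCc5ccccc5)c(Br)c4O[C@H](c4cc(OCc5ccccc5)c(OCc5ccccc5)c(OCc5ccccc5)c4)[C@@H]3O)c2O[C@@H]1c1cc(OCc5ccccc5)c(OCc5ccccc5)c(OCc5ccccc5)c1)c1cc(OCc5ccccc5)c(OCc5ccccc5)c(OCc5ccccc5)c1 | intermediate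
15 | epigallocatechin-(4β→8)-epigallocatechin 3-O-gallate-(4β→8)-epigallocatechin (upper unit 2R,3R,4R; middle unit 2R,3R,4S; terminal unit 2R,3R) | O=C(O[C@@H]1[C@@H](c2c(O)cc(O)c3c2O[C@H](c2cc(O)c(O)c(O)c2)[C@H](O)C3)c2c(O)cc(O)c([C@H]3c4c(O)cc(O)cc4O[C@H](c4cc(O)c(O)c(O)c4)[C@@H]3O)c2O[C@@H]1c1cc(O)c(O)c(O)c1)c1cc(O)c(O)c(O)c1 | target

Total step count: 8. Longest linear sequence: 7 steps (1 → 3 → 5 → 9 → 11 → 12 → 14 → 15; steps 1, 2, 4, 5, 6, 7, 8).

Steps most likely to fail

Step 7 (key step). Ionisation of the hindered aryl sulfide by silver may be slow at the temperatures at which the liberated triflic acid begins to cleave or scramble the upper interflavan bond. Facial and C8/C6 selectivity may also erode as the mixture is warmed. The fallback sets out from 12 and separates ionisation from C–C bond formation. Silver triflate in CH2Cl2–methanol should exchange the thio group for methoxy, again on the β-face through the acyloxonium ion, to give the 4β-methoxy dimer F1. F1 and 3 are then condensed with catalytic TMSOTf in CH2Cl2 at −78 °C, where a C4–O bond ionises readily and only catalytic acid is present, and the route is rejoined at 14.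

Step 6. Orthogonality may be lost: the silyl triflate may also ionise the C4–S bond of 11, or the sulfide sulfur may capture the cation and the thio group migrate, leading to oligomers and scrambled thioethers. The fallback sets out from 3 and 7 and carries no sulfur. Compound 3 is esterified with 10 (DCC, DMAP) to octa-O-benzyl-epigallocatechin gallate F2. Compounds 7 and F2 (in excess) are coupled with catalytic TMSOTf at −78 °C to the bromo-capped dimer F3, whose lower unit has a C4 methylene. DDQ and 2-ethoxyethanol (4) then oxidise this only remaining benzylic CH2 to the 4β-(2-ethoxyethoxy) dimer F4, β through participation of the gallate. TMSOTf-catalysed condensation of F4 with 3 rejoins the route at 14.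

Step 8. The HBr released from the aryl bromide may cleave interflavan bonds, bromide may poison the catalyst so that debenzylation stalls, and long exposure may lead to over-reduction at the benzylic C2–O1 bonds. The fallback sets out from 14 and removes the halogen before any hydrogen gas is used. Palladium-catalysed transfer hydrodebromination (Pd(OAc)2/SPhos cat., HCO2Na, DMF, 80 °C) should give the bromine-free protected trimer F5 without touching the benzyl ethers. Hydrogenolysis of F5 over Pd(OH)2/C without additive then returns to the route at 15.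

Further compounds

F1 | step 7 | [8-bromo-penta-O-benzyl-epigallocatechin]-(4β→8)-[penta-O-benzyl-4β-methoxy-epigallocatechin 3-O-tri-O-benzylgallate] | O=C(O[C@@H]1[C@@H](OC)c2c(OCc5ccccc5)cc(OCc5ccccc5)c([C@H]3c4c(OCc5ccccc5)cc(OCc5ccccc5)c(Br)c4O[C@H](c4cc(OCc5ccccc5)c(OCc5ccccc5)c(OCc5ccccc5)c4)[C@@H]3O)c2O[C@@H]1c1cc(OCc5ccccc5)c(OCc5ccccc5)c(OCc5ccccc5)c1)c1cc(OCc5ccccc5)c(OCc5ccccc5)c(OCc5ccccc5)c1
F2 | step 6 | octa-O-benzyl-(−)-epigallocatechin gallate (penta-O-benzyl-epigallocatechin 3-O-[3,4,5-tris(benzyloxy)benzoate]) | O=C(O[C@@H]1Cc2c(OCc5ccccc5)cc(OCc5ccccc5)cc2O[C@@H]1c1cc(OCc5ccccc5)c(OCc5ccccc5)c(OCc5ccccc5)c1)c1cc(OCc5ccccc5)c(OCc5ccccc5)c(OCc5ccccc5)c1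
F3 | step 6 | [8-bromo-penta-O-benzyl-epigallocatechin]-(4β→8)-[penta-O-benzyl-epigallocatechin 3-O-tri-O-benzylgallate] | O=C(O[C@@H]1Cc2c(OCc5ccccc5)cc(OCc5ccccc5)c([C@H]3c4c(OCc5ccccc5)cc(OCc5ccccc5)c(Br)c4O[C@H](c4cc(OCc5ccccc5)c(OCc5ccccc5)c(OCc5ccccc5)c4)[C@@H]3O)c2O[C@@H]1c1cc(OCc5ccccc5)c(OCc5ccccc5)c(OCc5ccccc5)c1)c1cc(OCc5ccccc5)c(OCc5ccccc5)c(OCc5ccccc5)c1
F4 | step 6 | [8-bromo-penta-O-benzyl-epigallocatechin]-(4β→8)-[penta-O-benzyl-4β-(2-ethoxyethoxy)-epigallocatechin 3-O-tri-O-benzylgallate] | O=C(O[C@@H]1[C@@H](OCCOCC)c2c(OCc5ccccc5)cc(OCc5ccccc5)c([C@H]3c4c(OCc5ccccc5)cc(OCc5ccccc5)c(Br)c4O[C@H](c4cc(OCc5ccccc5)c(OCc5ccccc5)c(OCc5ccccc5)c4)[C@@H]3O)c2O[C@@H]1c1cc(OCc5ccccc5)c(OCc5ccccc5)c(OCc5ccccc5)c1)c1cc(OCc5ccccc5)c(OCc5ccccc5)c(OCc5ccccc5)c1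
F5 | step 8 | [penta-O-benzyl-epigallocatechin]-(4β→8)-[penta-O-benzyl-epigallocatechin 3-O-tri-O-benzylgallate]-(4β→8)-[penta-O-benzyl-epigallocatechin] | O=C(O[C@@H]1[C@@H](c2c(OCc5ccccc5)cc(OCc5ccccc5)c3c2O[C@H](c2cc(OCc5ccccc5)c(OCc5ccccc5)c(OCc5ccccc5)c2)[C@H](O)C3)c2c(OCc5ccccc5)cc(OCc5ccccc5)c([C@H]3c4c(OCc5ccccc5)cc(OCc5ccccc5)cc4O[C@H](c4cc(OCc5ccccc5)c(OCc5ccccc5)c(OCc5ccccc5)c4)[C@@H]3O)c2O[C@@H]1c1cc(OCc5ccccc5)c(OCc5ccccc5)c(OCc5ccccc5)c1)c1cc(OCc5ccccc5)c(OCc5ccccc5)c(OCc5ccccc5)c1
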